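I cannot see the first hours of this flask in the earlier runs: their first reading comes at 2.50 d. What they do show is how two routes share the coupling partner.

| setting | ash | oak | birch | flask |
|---|---|---|---|---|
| substrate | 0.28 M | 0.44 M | 0.20 M | 0.20 M |
| coupling partner | 1 equiv | 1 equiv | 1 equiv | 1.00 equiv |
| free catalyst | 1 mol% | 1 mol% | 2 mol% | 1 mol% |
| remark | run made earlier | run made earlier | run made earlier |  |
| time |  |  |  | 15 d |

| run | time / d | target / % | uncatalysed product / % |
|---|---|---|---|
| ash | 2.50 | 27.2 | 45.7 |
| ash | 5.00 | 38.0 | 50.0 |
| ash | 6.00 | 39.1 | 49.6 |
| ash | 10.0 | 44.2 | 51.9 |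
| oak | 2.50 | 34.3 | 48.2 |
| oak | 5.00 | 42.2 | 50.7 |
| oak | 6.00 | 44.5 | 51.4 |
| oak | 10.0 | 47.0 | 50.5 |
| birch | 2.50 | 39.0 | 32.1 |
| birch | 5.00 | 52.8 | 35.2 |
| birch | 6.00 | 54.8 | 36.4 |
| birch | 10.0 | 60.0 | 37.1 |

(each reading ± 0.5 percentage points)

- a reading or a percentage of target counts all its forms, free or not

* ratio of target to uncatalysed product at 1.0 h
* ratio of target to uncatalysed product at 15 d

I take uncatalysed product to form at a rate proportional to substrate times partner, and target at a rate proportional to substrate times catalyst. With equal charges, let y be the fraction of partner left, read as what the two products have not used. The catalysed route then runs at u/y times the uncatalysed one, with u a constant of the run.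

Ash at 2.50 d has a target-to-uncatalysed ratio of 0.595 with y at 27.1 %. Multiplying the ratio by the mean y gives a first u of 0.378. Now I put that back in. Each portion of partner used goes to target with the share u/(y+u), and summing these portions makes target equal to u times the logarithm of (y+u) at the start over (y+u) now, which returns 0.361. This u, the catalysed rate over the uncatalysed rate with partner at full charge, is a selectivity factor. The same rounds give 0.767 for birch, twice the ash value, with twice the loading and less substrate. Oak, with ash's loading and more substrate, gives 0.393. So I take u as proportional to loading and free of concentration, and this flask keeps ash's u.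

For time, y/(y+u) decays exponentially at λ = k·c·u, with k the uncatalysed rate constant and c the substrate charge. Ash gives λ = 0.216 d⁻¹, and the flask's smaller c gives 0.154 d⁻¹. By 15 d that quantity has fallen to 0.0730, so I reckon target at 45.2 %, uncatalysed product at 52.0 % and a ratio of 0.870. At 1.0 h my ratio is u, assuming target appears as soon as substrate is taken up; the earlier runs hold no reading that early.

The forecast gives 0.45 and 0.87, on the suggestion that “the catalyst is tied up by substrate or partner”; its first figure is higher than my u, and its second stands level with mine.

The flask gives ratios of 0.0450 at 1.0 h and 0.868 at 15 d.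

    substrate + free catalyst → free catalyst + open intermediate (k = 3.80 L mol⁻¹ h⁻¹)
    free catalyst + open intermediate ⇌ catalyst intermediate (K = 54.0 L mol⁻¹, k = 290 L mol⁻¹ h⁻¹)
    coupling partner + catalyst intermediate → free catalyst + target (k = 25.0 L mol⁻¹ h⁻¹)
    2 substrate → self-condensation product (k = 6.40 × 10⁻⁵ L mol⁻¹ h⁻¹)
    crystals ⇌ target, rate k5*(cs5 - [target]) while solid is left; crystals form when [target] > cs5 (solubility = 37.0 mM, k = 0.520 h⁻¹)
    substrate + coupling partner → uncatalysed product (k = 0.0860 L mol⁻¹ h⁻¹)

My late ratio from u stands beside the computed one, but the early one does not. At the start of the flask the opening of substrate runs at 0.442 of the uncatalysed rate, while catalyst intermediate, which gives target with the partner, is made 1.00 times as fast as it is used up at 0.975 d, long after 1.0 h.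

Take a second flask, like this one but with 4 mol% of free catalyst. There u becomes 1.45, and with the partner taken as used up, uncatalysed product comes to 24.0 % and the ratio to 3.17. Computed, that flask holds 23.6 % uncatalysed product at a ratio of 3.21, with hardly any partner left (0.34 % of its charge).

(Readings and results are simulated with constants of no real substance; scatter was added.)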